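**Plan**
- Retrosynthetic cuts: (a) the C2'–C3' bond of the trienamide (Heck), which releases the iodo-dienamide of 2-amino-3-hydroxycyclopentenone; (b) the N–C2 bond of the ring enamide (copper amidation of a 2-iodoenone); (c) the C5–C6 bond of the cyclohexenone together with the O–C6 bond of the oxirane (intramolecular Darzens); (d) the acyl–alkyne bond and the two C–C bonds at the carbinol carbon C4.
- Enabling feature: in the 7-oxabicyclo[4.1.0]hept-3-en-2-one core, oxirane carbon C6 is alpha to the C1 ketone and oxirane carbon C5 sits on the quaternary carbinol C4. C6 can therefore be an α-chloro-ketone carbon and C5 a non-enolisable aldehyde, held in reach by a Z C2=C3 alkene, and one closure builds the carbocycle (ring A) and the oxirane (ring B).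
- Forward order: glycerate → quaternary carbinol (vinyl and ethynyl arms) → chloromethyl ynone → aldehyde → Z-enone → ring A and ring B in one step → 2-iodination → amide side chain → Heck coupling → desilylation.
- Stereochemistry: C4 comes from (R)-glycerate by chelation-controlled alkynylation (the auxiliary carbon then becomes C5); C5 and C6 come from C4 in the Darzens step; the side-chain methyl centre comes from (S)-3-bromo-2-methylpropan-1-ol. Alkene geometry comes from Lindlar reduction (Z), Wittig (E), Takai (E) and Heck (E).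

Key step: step 8

Remark: the drawn descriptors correspond to a (1S,5R,6R) core in which the C4 hydroxyl is anti to the oxirane oxygen, and the route is built for this arrangement. Cyclohexenone numbering is used for the core: C1 ketone, C2 (N-bearing), C3, C4 (carbinol), C5 and C6 (oxirane carbons, C6 next to C1).

**Route**

Step 1
Reactants: 1 methyl (4R)-2,2-dimethyl-1,3-dioxolane-4-carboxylate
Product: 2 (4R)-N-methoxy-N,2,2-trimethyl-1,3-dioxolane-4-carboxamide
Conditions: MeNHOMe·HCl, iPrMgCl, THF, −20 °C to 0 °C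
Reagents that add atoms: N,O-dimethylhydroxylamine hydrochloride, CNOC.Cl
Why: Weinreb aminolysis of the ester by the magnesium amide should proceed at low temperature without enolising the α-alkoxy stereocentre.

Step 2
Reactants: 2 (4R)-N-methoxy-N,2,2-trimethyl-1,3-dioxolane-4-carboxamide
Product: 3 1-[(4R)-2,2-dimethyl-1,3-dioxolan-4-yl]prop-2-en-1-one
Conditions: CH2=CHMgBr, THF, −78 °C to −20 °C; inverse quench into cold 1 M HCl
Reagents that add atoms: vinylmagnesium bromide, C=C[Mg]Br
Why: The chelated tetrahedral adduct of the Weinreb amide stops the Grignard addition at the ketone stage, and the cold acidic quench should prevent both Michael addition of the liberated hydroxylamine and enolisation of the α-centre.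

Step 3
Reactants: 3 1-[(4R)-2,2-dimethyl-1,3-dioxolan-4-yl]prop-2-en-1-one
Product: 4 (3R)-3-[(4R)-2,2-dimethyl-1,3-dioxolan-4-yl]pent-1-en-4-yn-3-ol
Conditions: MgBr2·OEt2, CH2Cl2, −78 °C; then HC≡CMgBr (THF), −78 °C; aq. NH4Cl
Reagents that add atoms: ethynylmagnesium bromide, C#C[Mg]Br
Why: In a Cram-chelate addition magnesium should bridge the ketone oxygen and the dioxolane α-oxygen, so the alkynyl Grignard (1,2-selective towards enones) attacks the face opposite the dioxolane CH2 and sets the quaternary carbinol as 3R; any minor epimer is a diastereomer and should be separable by chromatography.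

Step 4
Reactants: 4 (3R)-3-[(4R)-2,2-dimethyl-1,3-dioxolan-4-yl]pent-1-en-4-yn-3-ol
Product: 5 triethyl{[(3R)-3-[(4R)-2,2-dimethyl-1,3-dioxolan-4-yl]pent-1-en-4-yn-3-yl]oxy}silane
Conditions: TESOTf, 2,6-lutidine, CH2Cl2, −78 °C to 0 °C
Reagents that add atoms: triethylsilyl trifluoromethanesulfonate, CC[Si](CC)(CC)OS(=O)(=O)C(F)(F)F
Why: Silyl triflate with a hindered pyridine base is the standard silylation of hindered tertiary alcohols, and the non-chelating silyl ether is later needed for the stereocontrol of step 8.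

Step 5
Reactants: 5 triethyl{[(3R)-3-[(4R)-2,2-dimethyl-1,3-dioxolan-4-yl]pent-1-en-4-yn-3-yl]oxy}silane
Product: 6 (5R)-1-chloro-5-[(4R)-2,2-dimethyl-1,3-dioxolan-4-yl]-5-[(triethylsilyl)oxy]hept-6-en-3-yn-2-one
Conditions: n-BuLi, THF, −78 °C; then ClCH2C(O)N(OMe)Me, −78 °C to −20 °C; inverse quench into cold 1 M HCl
Reagents that add atoms: 2-chloro-N-methoxy-N-methylacetamide, CON(C)C(=O)CCl
Why: Acylation of the lithium acetylide by the Weinreb amide should stop at the chloromethyl ynone because the tetrahedral chelate survives until the acidic quench.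

Step 6
Reactants: 6 (5R)-1-chloro-5-[(4R)-2,2-dimethyl-1,3-dioxolan-4-yl]-5-[(triethylsilyl)oxy]hept-6-en-3-yn-2-one
Product: 7 (2R)-6-chloro-2-ethenyl-5-oxo-2-[(triethylsilyl)oxy]hex-3-ynal
Conditions: H5IO6, EtOAc, rt
Reagents that add atoms: none
Why: Periodic acid should hydrolyse the terminal acetonide and cleave the liberated 1,2-diol in one pot, turning the former dioxolane carbon into the non-enolisable aldehyde (future C5) while the tertiary silyl ether and the ynone are expected to survive.

Step 7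
Reactants: 7 (2R)-6-chloro-2-ethenyl-5-oxo-2-[(triethylsilyl)oxy]hex-3-ynal
Product: 8 (2R,3Z)-6-chloro-2-ethenyl-5-oxo-2-[(triethylsilyl)oxy]hex-3-enal
Conditions: H2 (1 atm), Pd/CaCO3 poisoned with Pb(OAc)2 (Lindlar catalyst), quinoline, EtOAc, 0 °C, stopped after one equivalent
Reagents that add atoms: none
Why: Lindlar semi-hydrogenation delivers both hydrogens syn and should give the Z-enone, the poisoned catalyst sparing the hindered terminal vinyl group, the aldehyde and the C–Cl bond.

Step 8
Reactants: 8 (2R,3Z)-6-chloro-2-ethenyl-5-oxo-2-[(triethylsilyl)oxy]hex-3-enal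
Product: 10 (1S,5R,6R)-5-ethenyl-5-[(triethylsilyl)oxy]-7-oxabicyclo[4.1.0]hept-3-en-2-one, via lithium chlorohydrin alkoxide 9 (not isolated)
Conditions: LiOt-Bu (1.1 equiv), THF (0.01 M), −78 °C to 0 °C
Reagents that add atoms: none
Why: Intramolecular Darzens condensation: the alkoxide base reversibly deprotonates the only acidic position (the CH2Cl carbon), the enolate carbon adds to the aldehyde (6-(enolendo)-exo-trig aldol, closing the cyclohexenone ring through the C5–C6 bond), and the new alkoxide displaces chloride from the neighbouring carbon (3-exo-tet, inversion at C6) to close the oxirane. The closest known reaction type is the base-mediated Darzens reaction of α-chloro ketones with aldehydes, including its ring-forming intramolecular variants. C5 is controlled by the quaternary C4 centre: in the lithium-bridged half-chair the aldehyde oxygen is pseudo-axial and anti to the pseudo-axial, non-chelating C4–OSiEt3 bond (Cornforth arrangement, vinyl pseudo-equatorial), so the new C–O bond should form trans to the silyloxy group. C6 follows from C5, because the fused oxirane can only be cis and only the trans-chlorohydrin alkoxide reaches the anti-periplanar geometry for displacement, while the cis epimer can return by retro-aldol or C6 enolisation. The step needs chemoselectivity and anti selectivity between silyloxy group and oxirane oxygen; the substrate secures the first by having one enolisable site, one non-enolisable acceptor and a Z-alkene that holds the ends together, and the second by the C4 stereocentre. The product has no enolisable hydrogen and should be stable to the base.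

Step 9
Reactants: 10 (1S,5R,6R)-5-ethenyl-5-[(triethylsilyl)oxy]-7-oxabicyclo[4.1.0]hept-3-en-2-one
Product: 11 (1S,5R,6R)-5-ethenyl-3-iodo-5-[(triethylsilyl)oxy]-7-oxabicyclo[4.1.0]hept-3-en-2-one
Conditions: I2, pyridine, CH2Cl2, 0 °C to rt
Reagents that add atoms: iodine, [I][I]
Why: Pyridine-mediated α-iodination of enones (conjugate addition, iodination of the enolate, elimination) should give the 2-iodoenone without touching the isolated vinyl group or the oxirane.

Step 10
Reactants: 12 (2S)-3-bromo-2-methylpropan-1-ol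
Product: 13 (2R)-2-methylhexan-1-ol
Conditions: n-PrMgCl (3 equiv), Li2CuCl4 (3 mol %), THF, −20 °C to rt
Reagents that add atoms: n-propylmagnesium chloride, CCC[Mg]Cl
Why: Copper-catalysed sp3–sp3 Grignard cross-coupling of the primary bromide (the first equivalent forms the magnesium alkoxide) leaves the stereocentre untouched, the descriptor changing from S to R only through the priority change.

Step 11
Reactants: 13 (2R)-2-methylhexan-1-ol
Product: 15 ethyl (2E,4R)-2,4-dimethyloct-2-enoate, via (R)-2-methylhexanal 14 (not isolated)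
Conditions: TEMPO (10 mol %), PhI(OAc)2, CH2Cl2, rt; then Ph3P=C(Me)CO2Et, 40 °C
Reagents that add atoms: ethyl 2-(triphenylphosphoranylidene)propanoate, CCOC(=O)C(C)=P(c1ccccc1)(c1ccccc1)c1ccccc1
Why: Nitroxyl-catalysed oxidation gives the epimerisable aldehyde under non-basic conditions, and the stabilised α-methyl ylide added to the same flask should give the E-trisubstituted enoate (Wittig reaction).

Step 12
Reactants: 15 ethyl (2E,4R)-2,4-dimethyloct-2-enoate
Product: 16 (2E,4R)-2,4-dimethyloct-2-enamide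
Conditions: AlMe3, NH4Cl, toluene, 0 °C to 50 °C
Reagents that add atoms: ammonium chloride, [NH4+].[Cl-]
Why: The aluminium amide formed from AlMe3 and NH4Cl should convert the hindered conjugated ester directly into the primary amide (Weinreb aminolysis) without conjugate addition.

Step 13
Reactants: 11 (1S,5R,6R)-5-ethenyl-3-iodo-5-[(triethylsilyl)oxy]-7-oxabicyclo[4.1.0]hept-3-en-2-one; 16 (2E,4R)-2,4-dimethyloct-2-enamide
Product: 17 (2E,4R)-N-[(1S,5R,6R)-5-ethenyl-2-oxo-5-[(triethylsilyl)oxy]-7-oxabicyclo[4.1.0]hept-3-en-3-yl]-2,4-dimethyloct-2-enamide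
Conditions: CuI (10 mol %), N,N'-dimethylethylenediamine (20 mol %), K2CO3, toluene, 50 °C
Reagents that add atoms: none
Why: Goldberg-type copper-catalysed amidation of the vinyl iodide with the primary amide should give the 2-acylamino enone, the silyl ether keeping the anti-hydroxy oxirane from Payne rearrangement under the carbonate base.

Step 14
Reactants: 18 cyclopentane-1,3-dione
Product: 19 2-(hydroxyimino)cyclopentane-1,3-dione
Conditions: NaNO2, 1 M HCl, H2O, 0 °C
Reagents that add atoms: sodium nitrite, [Na+].[O-]N=O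
Why: Nitrosation of the highly enolised 1,3-dione at C2 and tautomerisation should give the oxime.

Step 15
Reactants: 19 2-(hydroxyimino)cyclopentane-1,3-dione
Product: 20 2-amino-3-hydroxycyclopent-2-en-1-one hydrochloride
Conditions: H2 (3 atm), 10% Pd/C, HCl, EtOH, rt
Reagents that add atoms: hydrogen chloride, Cl
Why: Catalytic hydrogenation of the oxime gives the amine, trapped as the hydrochloride of its stable enol tautomer so that self-condensation is avoided.

Step 16
Reactants: 21 ethyl (2E)-4-oxobut-2-enoate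
Product: 22 ethyl (2E,4E)-5-iodopenta-2,4-dienoate
Conditions: CrCl2, CHI3, THF, 0 °C, dark
Reagents that add atoms: iodoform, IC(I)I
Why: Takai olefination of the aldehyde with the geminal dichromium species from iodoform should give the E-vinyl iodide and leave the enoate untouched.

Step 17
Reactants: 22 ethyl (2E,4E)-5-iodopenta-2,4-dienoate
Product: 23 (2E,4E)-5-iodopenta-2,4-dienoic acid
Conditions: LiOH·H2O, THF/H2O, 0 °C to rt; then 1 M HCl
Reagents that add atoms: lithium hydroxide, [Li+].[OH-]
Why: Mild saponification should hydrolyse the ethyl ester without isomerising the diene or displacing the vinyl iodide.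

Step 18
Reactants: 23 (2E,4E)-5-iodopenta-2,4-dienoic acid; 20 2-amino-3-hydroxycyclopent-2-en-1-one hydrochloride
Product: 25 (2E,4E)-N-(2-hydroxy-5-oxocyclopent-1-en-1-yl)-5-iodopenta-2,4-dienamide, via dienoyl chloride 24 (not isolated)
Conditions: (COCl)2, DMF (cat.), CH2Cl2, 0 °C to rt, evaporate; then 20, pyridine, DMF, 0 °C to rt
Reagents that add atoms: none
Why: The acid chloride acylates the weakly nucleophilic enaminone (any O-acyl product should rearrange to nitrogen) to give the vinylogous-acid amide found in the target.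

Step 19
Reactants: 17 (2E,4R)-N-[(1S,5R,6R)-5-ethenyl-2-oxo-5-[(triethylsilyl)oxy]-7-oxabicyclo[4.1.0]hept-3-en-3-yl]-2,4-dimethyloct-2-enamide; 25 (2E,4E)-N-(2-hydroxy-5-oxocyclopent-1-en-1-yl)-5-iodopenta-2,4-dienamide
Product: 26 (2E,4R)-N-[(1S,5R,6R)-5-[(1E,3E,5E)-7-[(2-hydroxy-5-oxocyclopent-1-en-1-yl)amino]-7-oxohepta-1,3,5-trien-1-yl]-2-oxo-5-[(triethylsilyl)oxy]-7-oxabicyclo[4.1.0]hept-3-en-3-yl]-2,4-dimethyloct-2-enamide
Conditions: Pd(OAc)2 (10 mol %), n-Bu4NCl, NaHCO3, DMF, 40 °C, dark
Reagents that add atoms: none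
Why: In this Heck reaction the dienyl–palladium species should add to the terminal carbon of the vinyl group and, because C4 is quaternary, β-hydride elimination can only occur towards the new chain, giving the E-alkene with retention of the dienyl iodide geometry.

Step 20
Reactants: 26 (2E,4R)-N-[(1S,5R,6R)-5-[(1E,3E,5E)-7-[(2-hydroxy-5-oxocyclopent-1-en-1-yl)amino]-7-oxohepta-1,3,5-trien-1-yl]-2-oxo-5-[(triethylsilyl)oxy]-7-oxabicyclo[4.1.0]hept-3-en-3-yl]-2,4-dimethyloct-2-enamide
Product: 27 (2E,4R)-N-[(1S,5R,6R)-5-hydroxy-5-[(1E,3E,5E)-7-[(2-hydroxy-5-oxocyclopent-1-en-1-yl)amino]-7-oxohepta-1,3,5-trien-1-yl]-2-oxo-7-oxabicyclo[4.1.0]hept-3-en-3-yl]-2,4-dimethyloct-2-enamide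
Conditions: HF·pyridine, pyridine, THF, 0 °C to rt
Reagents that add atoms: none
Why: Buffered hydrogen fluoride should cleave the tertiary triethylsilyl ether without opening the oxirane or isomerising the triene, and the acidic medium avoids alkoxide-driven Payne rearrangement.

**Compound list**
1 | methyl (4R)-2,2-dimethyl-1,3-dioxolane-4-carboxylate | COC(=O)[C@H]1COC(C)(C)O1 | starting material
2 | (4R)-N-methoxy-N,2,2-trimethyl-1,3-dioxolane-4-carboxamide | CON(C)C(=O)[C@H]1COC(C)(C)O1 | intermediate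
3 | 1-[(4R)-2,2-dimethyl-1,3-dioxolan-4-yl]prop-2-en-1-one | C=CC(=O)[C@H]1COC(C)(C)O1 | intermediate
4 | (3R)-3-[(4R)-2,2-dimethyl-1,3-dioxolan-4-yl]pent-1-en-4-yn-3-ol | C#C[C@](O)(C=C)[C@H]1COC(C)(C)O1 | intermediate
5 | triethyl{[(3R)-3-[(4R)-2,2-dimethyl-1,3-dioxolan-4-yl]pent-1-en-4-yn-3-yl]oxy}silane | C#C[C@](O[Si](CC)(CC)CC)(C=C)[C@H]1COC(C)(C)O1 | intermediate
6 | (5R)-1-chloro-5-[(4R)-2,2-dimethyl-1,3-dioxolan-4-yl]-5-[(triethylsilyl)oxy]hept-6-en-3-yn-2-one | ClCC(=O)C#C[C@](O[Si](CC)(CC)CC)(C=C)[C@H]1COC(C)(C)O1 | intermediate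
7 | (2R)-6-chloro-2-ethenyl-5-oxo-2-[(triethylsilyl)oxy]hex-3-ynal | ClCC(=O)C#C[C@](O[Si](CC)(CC)CC)(C=C)C=O | intermediate
8 | (2R,3Z)-6-chloro-2-ethenyl-5-oxo-2-[(triethylsilyl)oxy]hex-3-enal | ClCC(=O)/C=C\[C@](O[Si](CC)(CC)CC)(C=C)C=O | intermediate
9 | lithium (1S,2R,6R)-2-chloro-6-ethenyl-3-oxo-6-[(triethylsilyl)oxy]cyclohex-4-en-1-olate (trans-chlorohydrin alkoxide) | [Li+].O=C1C=C[C@](O[Si](CC)(CC)CC)(C=C)[C@H]([O-])[C@H]1Cl | intermediate (not isolated)
10 | (1S,5R,6R)-5-ethenyl-5-[(triethylsilyl)oxy]-7-oxabicyclo[4.1.0]hept-3-en-2-one | C1=C[C@](O[Si](CC)(CC)CC)(C=C)[C@@H]2O[C@@H]2C1=O | intermediate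
11 | (1S,5R,6R)-5-ethenyl-3-iodo-5-[(triethylsilyl)oxy]-7-oxabicyclo[4.1.0]hept-3-en-2-one | IC1=C[C@](O[Si](CC)(CC)CC)(C=C)[C@@H]2O[C@@H]2C1=O | intermediate
12 | (2S)-3-bromo-2-methylpropan-1-ol | OC[C@H](C)CBr | starting material
13 | (2R)-2-methylhexan-1-ol | CCCC[C@@H](C)CO | intermediate
14 | (2R)-2-methylhexanal | CCCC[C@@H](C)C=O | intermediate (not isolated)
15 | ethyl (2E,4R)-2,4-dimethyloct-2-enoate | CCCC[C@@H](C)/C=C(\C)C(=O)OCC | intermediate
16 | (2E,4R)-2,4-dimethyloct-2-enamide | CCCC[C@@H](C)/C=C(\C)C(N)=O | intermediate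
17 | (2E,4R)-N-[(1S,5R,6R)-5-ethenyl-2-oxo-5-[(triethylsilyl)oxy]-7-oxabicyclo[4.1.0]hept-3-en-3-yl]-2,4-dimethyloct-2-enamide | CCCC[C@@H](C)/C=C(\C)C(=O)NC1=C[C@](O[Si](CC)(CC)CC)(C=C)[C@@H]2O[C@@H]2C1=O | intermediate
18 | cyclopentane-1,3-dione | O=C1CCC(=O)C1 | starting material
19 | 2-(hydroxyimino)cyclopentane-1,3-dione | ON=C1C(=O)CCC1=O | intermediate
20 | 2-amino-3-hydroxycyclopent-2-en-1-one hydrochloride | Cl.NC1=C(O)CCC1=O | intermediate
21 | ethyl (2E)-4-oxobut-2-enoate | CCOC(=O)/C=C/C=O | starting material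
22 | ethyl (2E,4E)-5-iodopenta-2,4-dienoate | CCOC(=O)/C=C/C=C/I | intermediate
23 | (2E,4E)-5-iodopenta-2,4-dienoic acid | OC(=O)/C=C/C=C/I | intermediate
24 | (2E,4E)-5-iodopenta-2,4-dienoyl chloride | ClC(=O)/C=C/C=C/I | intermediate (not isolated)
25 | (2E,4E)-N-(2-hydroxy-5-oxocyclopent-1-en-1-yl)-5-iodopenta-2,4-dienamide | O=C(/C=C/C=C/I)NC1=C(O)CCC1=O | intermediate
26 | (2E,4R)-N-[(1S,5R,6R)-5-[(1E,3E,5E)-7-[(2-hydroxy-5-oxocyclopent-1-en-1-yl)amino]-7-oxohepta-1,3,5-trien-1-yl]-2-oxo-5-[(triethylsilyl)oxy]-7-oxabicyclo[4.1.0]hept-3-en-3-yl]-2,4-dimethyloct-2-enamide | CCCC[C@@H](C)/C=C(\C)C(=O)NC1=C[C@](O[Si](CC)(CC)CC)(/C=C/C=C/C=C/C(=O)NC2=C(O)CCC2=O)[C@@H]2O[C@@H]2C1=O | intermediate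
27 | (2E,4R)-N-[(1S,5R,6R)-5-hydroxy-5-[(1E,3E,5E)-7-[(2-hydroxy-5-oxocyclopent-1-en-1-yl)amino]-7-oxohepta-1,3,5-trien-1-yl]-2-oxo-7-oxabicyclo[4.1.0]hept-3-en-3-yl]-2,4-dimethyloct-2-enamide | CCCC[C@@H](C)/C=C(\C)C(=O)NC1=C[C@](O)(/C=C/C=C/C=C/C(=O)NC2=C(O)CCC2=O)[C@@H]2O[C@@H]2C1=O | target

**Summary**
Total step count: 20.
Longest linear sequence: 12 steps (steps 1–9, 13, 19 and 20).

Steps most likely to fail:

Step 8. The anionic cascade may suffer from poor facial selectivity in the aldol addition, from migration of the triethylsilyl group onto the new alkoxide before chloride is displaced, or from intermolecular condensation. The fallback separates C–C bond formation from oxirane closure. It sets out from 8: soft enolisation with MgBr2·OEt2 and i-Pr2NEt in CH2Cl2 at −20 °C (a magnesium aldolate, no free alkoxide) should give the chlorohydrin (4R,5S,6R)-6-chloro-4-ethenyl-5-hydroxy-4-[(triethylsilyl)oxy]cyclohex-2-en-1-one F1, whose C6 epimer converges by enolisation. After purification, brief treatment of the chlorohydrin with K2CO3 in MeCN at 0 °C closes the oxirane, and the sequence comes back to the route at 10.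

Step 13. The coupling may stall because the conjugated primary amide is a weak nucleophile, or the epoxy ketone may degrade under carbonate at 50 °C. The fallback brings nitrogen in as azide at room temperature and acylates afterwards. It sets out from 11: copper-catalysed azidation (NaN3, CuI, sodium ascorbate, N,N'-dimethylethylenediamine, EtOH/H2O, rt) should give (1S,5R,6R)-3-azido-5-ethenyl-5-[(triethylsilyl)oxy]-7-oxabicyclo[4.1.0]hept-3-en-2-one F2, and Staudinger reduction (PMe3, THF/H2O) the amino enone (1S,5R,6R)-3-amino-5-ethenyl-5-[(triethylsilyl)oxy]-7-oxabicyclo[4.1.0]hept-3-en-2-one F3. In parallel, ester 15 is hydrolysed (LiOH) to (2E,4R)-2,4-dimethyloct-2-enoic acid F4, which (COCl)2 converts into (2E,4R)-2,4-dimethyloct-2-enoyl chloride F5. Acylation of the amino enone with this chloride and pyridine comes back to the route at 17.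

Step 19. The hindered allylic silyl ether may insert slowly, so that self-coupling of the iodo-dienamide or base- and heat-induced decomposition of the epoxy enone takes over. The fallback replaces the Heck reaction by metathesis and Suzuki–Miyaura coupling. It sets out from 17: desilylation (HF·pyridine) should give (2E,4R)-N-[(1S,5R,6R)-5-ethenyl-5-hydroxy-2-oxo-7-oxabicyclo[4.1.0]hept-3-en-3-yl]-2,4-dimethyloct-2-enamide F6. Cross-metathesis of this tertiary allylic alcohol with vinylboronic acid pinacol ester (second-generation Hoveyda–Grubbs catalyst, CH2Cl2, 40 °C) should give (2E,4R)-N-[(1S,5R,6R)-5-hydroxy-2-oxo-5-[(E)-2-(4,4,5,5-tetramethyl-1,3,2-dioxaborolan-2-yl)ethenyl]-7-oxabicyclo[4.1.0]hept-3-en-3-yl]-2,4-dimethyloct-2-enamide F7. Coupling of this boronate with 25 (Pd(PPh3)4, TlOEt, THF/H2O, rt) comes back to the route at 27.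

**Further compounds**
F1 | step 8 | (4R,5S,6R)-6-chloro-4-ethenyl-5-hydroxy-4-[(triethylsilyl)oxy]cyclohex-2-en-1-one | O=C1C=C[C@](O[Si](CC)(CC)CC)(C=C)[C@H](O)[C@H]1Cl
F2 | step 13 | (1S,5R,6R)-3-azido-5-ethenyl-5-[(triethylsilyl)oxy]-7-oxabicyclo[4.1.0]hept-3-en-2-one | [N-]=[N+]=NC1=C[C@](O[Si](CC)(CC)CC)(C=C)[C@@H]2O[C@@H]2C1=O
F3 | step 13 | (1S,5R,6R)-3-amino-5-ethenyl-5-[(triethylsilyl)oxy]-7-oxabicyclo[4.1.0]hept-3-en-2-one | NC1=C[C@](O[Si](CC)(CC)CC)(C=C)[C@@H]2O[C@@H]2C1=O
F4 | step 13 | (2E,4R)-2,4-dimethyloct-2-enoic acid | CCCC[C@@H](C)/C=C(\C)C(O)=O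
F5 | step 13 | (2E,4R)-2,4-dimethyloct-2-enoyl chloride | CCCC[C@@H](C)/C=C(\C)C(Cl)=O
F6 | step 19 | (2E,4R)-N-[(1S,5R,6R)-5-ethenyl-5-hydroxy-2-oxo-7-oxabicyclo[4.1.0]hept-3-en-3-yl]-2,4-dimethyloct-2-enamide | CCCC[C@@H](C)/C=C(\C)C(=O)NC1=C[C@](O)(C=C)[C@@H]2O[C@@H]2C1=O
F7 | step 19 | (2E,4R)-N-[(1S,5R,6R)-5-hydroxy-2-oxo-5-[(E)-2-(4,4,5,5-tetramethyl-1,3,2-dioxaborolan-2-yl)ethenyl]-7-oxabicyclo[4.1.0]hept-3-en-3-yl]-2,4-dimethyloct-2-enamide | CCCC[C@@H](C)/C=C(\C)C(=O)NC1=C[C@](O)(/C=C/B2OC(C)(C)C(C)(C)O2)[C@@H]2O[C@@H]2C1=O
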